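The numbers in the tables are calculated with made-up constants.

Start from the constants: the proposed steps come without them, so read one from the runs.

common to all: substrate 0.14 M
- Friday's: partner 0.20 M; protic impurity 0.14 M; run made earlier
- Thursday's: partner 0.40 M; protic impurity 0.14 M; run made earlier
- east: partner 0.140 M; protic impurity 0.140 M; time 20 d
- north-west: partner 0.210 M; protic impurity 0.140 M; time 20 d
- north: partner 0.320 M; protic impurity 0.140 M; time 20 d

| run | time / d | target / % | substrate / % | open intermediate / % |
|---|---|---|---|---|
| Friday's | 1.04 | 1.7 | 88.8 | 9.1 |
| Friday's | 2.50 | 5.3 | 85.7 | 8.5 |
| Friday's | 5.00 | 10.8 | 80.5 | 7.8 |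
| Friday's | 8.00 | 18.8 | 73.8 | 8.0 |
| Friday's | 10.0 | 21.7 | 72.4 | 7.1 |
| Friday's | 15.0 | 29.3 | 63.5 | 5.8 |
| Thursday's | 1.04 | 5.3 | 86.6 | 8.9 |
| Thursday's | 1.67 | 8.1 | 84.0 | 7.2 |
| Thursday's | 3.00 | 12.9 | 78.0 | 7.6 |
| Thursday's | 5.00 | 22.0 | 71.0 | 6.7 |
| Thursday's | 8.00 | 31.8 | 61.9 | 6.4 |
| Thursday's | 15.0 | 49.8 | 45.6 | 4.7 |

(readings scatter by 0.5 percentage points)

- the numbers in the tables scatter with a standard deviation of 0.5 percentage points
- steps that have been proposed: substrate <-> open intermediate; partner -> second intermediate; open intermediate + second intermediate -> target; target -> over-reaction product; partner + protic impurity -> quenched reagent; partner <-> dormant form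

Look first at the open intermediate. It stands at 0.102 of the substrate in Friday's first row and at 0.103 in Thursday's last, so treat the two as one pool, a rapid pre-equilibrium. Add up Thursday's last row and you get 100%, so target is what the pool has lost.

Now count turnovers. The logarithm of the pool's fall is 0.367 on Friday's run and 0.687 on Thursday's, both at 15.0 d. Their ratio, 1.87, lies near the ratio of the partner charges, 2.00, but not near the ratio 4.33 of what stands after subtracting protic impurity, so reckon with the whole charge.

Divide by charge and time: 0.122 M⁻¹ d⁻¹ and 0.115 M⁻¹ d⁻¹. Take the geometric mean, 0.118 M⁻¹ d⁻¹, as the turnover constant, the turnovers of the pool per day and per molar of partner charged. Reckon a flask's count as constant times charge times time, and estimate the pool left as the exponential of minus that count.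

Substrate makes up 91.2% of the pool in those last rows, so substrate equals target at a count of 0.648.

- which of these there is most of at the end, counted by the substrate in it, east (target / open intermediate / substrate)
- which of these there is most of at the end, counted by the substrate in it, north-west (target / open intermediate / substrate)
- which of these there is most of at the end, counted by the substrate in it, north (target / open intermediate / substrate)
- the largest of these amounts at the end, in percent of the substrate charged, east
- the largest of these amounts at the end, in percent of the substrate charged, north-west
- the largest of these amounts at the end, in percent of the substrate charged, north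

My counts are 0.331 for east, 0.497 for north-west and 0.757 for north. East and north-west lie below the crossing and north above it. I commit to substrate at 65.5% in east, substrate at 55.5% in north-west and target at 53.1% in north.

The forecast, holding that “the two act as one pool”, names the same species at 67%, 57% and 51%, above my east figure and below my north figure.

The flask gives substrate at 66.6% in east, substrate at 56.9% in north-west and target at 50.2% in north.

    substrate ⇌ open intermediate (K = 0.100, k = 0.270 h⁻¹)
    partner → second intermediate (k = 0.720 h⁻¹)
    open intermediate + second intermediate → target (k = 0.0620 M⁻¹ h⁻¹)
    target → over-reaction product (k = 8.70 × 10⁻⁵ h⁻¹)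
    partner + protic impurity → quenched reagent (k = 0.130 M⁻¹ h⁻¹)
    partner ⇌ dormant form (K = 1.30, k = 0.00840 h⁻¹)

In east, substrate and open intermediate relax by their exchange alone with a half-life of 0.233 h, far shorter than the 6.8 d half-life of open intermediate by its coupling with second intermediate at 0.0393 d. East's count of 0.331 goes with 26.1% of target. Take the neighbour of east with 0.35 M of partner: its count of 0.828 lies above the crossing at 0.648, and it ends with target ahead, 53.4% against 41.2% of substrate.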